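**Retrosynthetic overview**

- Selaginellin A ⇐ its bis(methyl ether) (BBr3) ⇐ a [3+3] double aldol condensation that builds ring E (the cyclohexa-2,5-dienone) last. The C2–C3 and C5–C6 bonds are cut, giving acetone (C2–C1(=O)–C6, used as acetonedicarboxylic acid) and a 2-(diarylmethylidene)malonaldehyde (C3–C4–C5, with the exocyclic C4=C7 bond already in place).
- Enabling feature: in ring E the carbonyl C1 and the exocyclic alkene C4=C7 lie on a local mirror plane, so C1 is flanked by two equivalent α-CH (C2, C6) and C4 by two equivalent β-CH (C3, C5). Both ring C=C bonds are therefore enone α,β-bonds (aldol retron). Because C4 is a fully substituted sp2 carbon, the dialdehyde has no α-hydrogen and the product cannot aromatize to a phenol.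
- The dialdehyde ⇐ a diaryl(pyrimidin-5-yl)methanol. The pyrimidine is a temporary ring whose C4–C5–C6 is the masked malonaldehyde; N-methylation, alkaline ring fission and dehydration remove N1–C2–N3 and the hydroxyl.
- The carbinol ⇐ 5-lithiopyrimidine + a hindered benzophenone ⇐ Suzuki–Miyaura coupling at C–Cl and Sonogashira coupling at C–Br ⇐ lithiation of 2-bromo-4-chlorotoluene between the two halogens and benzoylation.
- Ring order: ring A (central benzene) and the three aryl rings are bought; the pyrimidine is introduced intact and dismantled; ring E is the only ring formed.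

Key step: step 6

Remark: Ar stands for the 4'-methoxy-3-[(4-methoxyphenyl)ethynyl]-4-methylbiphenyl-2-yl group (ring A with its substituents); the target has no stereocentre and no E/Z isomerism at C4=C7, and both phenols are carried as methyl ethers.

**Step 1**
Reactants: 1 2-bromo-4-chloro-1-methylbenzene; 2 N-methoxy-N-methylbenzamide
Product: 4 (2-bromo-6-chloro-3-methylphenyl)(phenyl)methanone, via aryllithium 3 (not isolated)
Conditions: LiN(iPr)2, THF, −78 °C; then 2, −78 → −40 °C; then H2O
Reagents that add atoms: none
Why: Directed ortho-lithiation removes the most acidic ring proton, the one between Br and Cl, the 2,6-dihaloaryllithium is stable at −78 °C, and acylation with the N-methoxy-N-methylamide stops at the ketone.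

**Step 2**
Reactants: 4 (2-bromo-6-chloro-3-methylphenyl)(phenyl)methanone; 5 1-ethynyl-4-methoxybenzene
Product: 6 {6-chloro-2-[(4-methoxyphenyl)ethynyl]-3-methylphenyl}(phenyl)methanone
Conditions: PdCl2(PPh3)2 (5 mol%), CuI (5 mol%), Et3N–DMF, 80 °C
Reagents that add atoms: none
Why: Sonogashira coupling, in which oxidative addition should occur only at the C–Br bond (activated by the ortho benzoyl group) because the C–Cl bond is inert to the PPh3-ligated palladium catalyst.

**Step 3**
Reactants: 6 {6-chloro-2-[(4-methoxyphenyl)ethynyl]-3-methylphenyl}(phenyl)methanone; 7 (4-methoxyphenyl)boronic acid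
Product: 8 Ar(phenyl)methanone
Conditions: Pd(OAc)2 (3 mol%), SPhos (6 mol%), K3PO4, toluene–H2O, 100 °C
Reagents that add atoms: none
Why: Suzuki–Miyaura coupling of an ortho-acyl-activated aryl chloride with an electron-rich biarylphosphine ligand, to which the internal alkyne and the ketone are inert.

**Step 4**
Reactants: 8 Ar(phenyl)methanone; 9 5-bromopyrimidine
Product: 11 (±)-Ar(phenyl)(pyrimidin-5-yl)methanol, via pyrimidin-5-yllithium 10 (not isolated)
Conditions: 9, n-BuLi, THF–Et2O, −100 °C; then 8, −100 → −70 °C; then H2O
Reagents that add atoms: none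
Why: Addition of an aryllithium to a diaryl ketone, the reaction by which diaryl(pyrimidin-5-yl)methanols of the fenarimol type are made; the carbinol centre forms racemic, which is irrelevant because it becomes sp2 in step 5.

**Step 5**
Reactants: 11 (±)-Ar(phenyl)(pyrimidin-5-yl)methanol
Product: 14 2-[Ar(phenyl)methylidene]propanedial, via pyrimidinium triflate 12 (not isolated), via malonaldehyde enolate 13 (not isolated)
Conditions: MeOTf, CH2Cl2, 0 → 25 °C; then 1 M NaOH, THF–H2O, 0 → 25 °C; then 2 M HCl (pH 1), 25 °C
Reagents that add atoms: sodium hydroxide [Na+].[OH-] and water O (the two aldehyde oxygens); methyl trifluoromethanesulfonate COS(=O)(=O)C(F)(F)F (N-methyl group and counter-ion of 12 only)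
Why: Quaternized pyrimidines are opened by hydroxide (addition next to the N-methyl nitrogen, ring fission, hydrolysis of the amidine and enamine links), which releases C4–C5–C6 as a 2-substituted malonaldehyde enolate, and on acidification the enol pushes out the tertiary, doubly benzylic hydroxyl (dehydration of a β-hydroxy aldehyde) to give the fully conjugated ylidene dialdehyde.

**Step 6**
Reactants: 14 2-[Ar(phenyl)methylidene]propanedial; 15 3-oxopentanedioic acid (acetonedicarboxylic acid)
Product: 17 4-[Ar(phenyl)methylidene]cyclohexa-2,5-dien-1-one, via diol ketone 16 (not isolated)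
Conditions: 15 (1.5 equiv), Et3N (0.2 equiv), THF, 0 → 25 °C; then TsOH·H2O (0.5 equiv), toluene, 50 °C
Reagents that add atoms: none
Why: Proposed new method: a decarboxylative double aldol [3+3] annulation in which the amine-generated enol of the β-keto diacid 15 adds to one formyl group of the non-enolizable dialdehyde 14, the adduct loses CO2, the remaining β-keto acid enol adds to the second formyl group, and a second decarboxylation gives diol ketone 16, which TsOH should dehydrate twice (acid-catalysed β-elimination through the enol) to the cross-conjugated dienone. The closest known reaction types are the amine-catalysed decarboxylative aldol addition of β-keto acids to aldehydes, the Robinson–Schöpf reaction (double condensation of acetonedicarboxylic acid with a dialdehyde and an amine, with loss of two CO2) and the [3+3] condensation of nitromalonaldehyde with acetone to 4-nitrophenol; what is new is the 2-ylidene malonaldehyde as the three-carbon partner, which should deliver a quinone methide instead of a phenol. The one ring formed, ring E, closes in the second aldol addition by a 6-(enolendo)-exo-trig attack of the enol carbon on the formyl group. The two carbinol stereocentres of 16 arise without control and both are erased by the dehydration, and the product has neither a stereocentre nor E/Z isomerism at the exocyclic alkene because C3 and C5 of the new ring are equivalent. The step needs 1,2-addition instead of conjugate or hetero-Diels–Alder addition (secured by the tetrasubstituted β-carbon, screened by two aryl groups of which one is 2,6-disubstituted), ring closure before dehydration (secured by the mild amine stage, in which β-hydroxy ketones persist, so that an E-enone unable to cyclize is avoided) and one molecule of 15 per molecule of 14 (secured by the intramolecular six-membered closure).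

**Step 7**
Reactants: 17 4-[Ar(phenyl)methylidene]cyclohexa-2,5-dien-1-one
Product: 18 selaginellin A
Conditions: BBr3, CH2Cl2, −78 → 0 °C; then H2O
Reagents that add atoms: none
Why: Lewis-acid cleavage of both aryl methyl ethers by BBr3, which the diaryl alkyne should tolerate and which only complexes the dienone carbonyl reversibly, so that the quinone methide is restored on aqueous work-up.

**Compound list**

1 | 2-bromo-4-chloro-1-methylbenzene | Cc1ccc(Cl)cc1Br | starting material
2 | N-methoxy-N-methylbenzamide | CON(C)C(=O)c1ccccc1 | starting material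
3 | (2-bromo-6-chloro-3-methylphenyl)lithium (formed in the flask) | [Li]c1c(Cl)ccc(C)c1Br | intermediate
4 | (2-bromo-6-chloro-3-methylphenyl)(phenyl)methanone | Cc1ccc(Cl)c(C(=O)c2ccccc2)c1Br | intermediate
5 | 1-ethynyl-4-methoxybenzene | C#Cc1ccc(OC)cc1 | starting material
6 | {6-chloro-2-[(4-methoxyphenyl)ethynyl]-3-methylphenyl}(phenyl)methanone | Cc1ccc(Cl)c(C(=O)c2ccccc2)c1C#Cc1ccc(OC)cc1 | intermediate
7 | (4-methoxyphenyl)boronic acid | COc1ccc(B(O)O)cc1 | starting material
8 | {4'-methoxy-3-[(4-methoxyphenyl)ethynyl]-4-methylbiphenyl-2-yl}(phenyl)methanone | Cc1ccc(-c2ccc(OC)cc2)c(C(=O)c2ccccc2)c1C#Cc1ccc(OC)cc1 | intermediate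
9 | 5-bromopyrimidine | Brc1cncnc1 | starting material
10 | pyrimidin-5-yllithium (formed in the flask) | [Li]c1cncnc1 | intermediate
11 | (±)-Ar(phenyl)(pyrimidin-5-yl)methanol | Cc1ccc(-c2ccc(OC)cc2)c(C(O)(c2ccccc2)c2cncnc2)c1C#Cc1ccc(OC)cc1 | intermediate
12 | (±)-5-[Ar(hydroxy)(phenyl)methyl]-1-methylpyrimidin-1-ium trifluoromethanesulfonate (formed in the flask) | Cc1ccc(-c2ccc(OC)cc2)c(C(O)(c2ccccc2)c2cnc[n+](C)c2)c1C#Cc1ccc(OC)cc1.[O-]S(=O)(=O)C(F)(F)F | intermediate
13 | sodium enolate of (±)-2-[Ar(hydroxy)(phenyl)methyl]propanedial (formed in the flask) | Cc1ccc(-c2ccc(OC)cc2)c(C(O)(C(C=O)=C[O-])c2ccccc2)c1C#Cc1ccc(OC)cc1.[Na+] | intermediate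
14 | 2-[Ar(phenyl)methylidene]propanedial | Cc1ccc(-c2ccc(OC)cc2)c(C(=C(C=O)C=O)c2ccccc2)c1C#Cc1ccc(OC)cc1 | intermediate
15 | 3-oxopentanedioic acid (acetonedicarboxylic acid) | O=C(CC(=O)O)CC(=O)O | starting material
16 | 3,5-dihydroxy-4-[Ar(phenyl)methylidene]cyclohexan-1-one, mixture of stereoisomers (formed in the flask) | Cc1ccc(-c2ccc(OC)cc2)c(C(=C2C(O)CC(=O)CC2O)c2ccccc2)c1C#Cc1ccc(OC)cc1 | intermediate
17 | 4-[Ar(phenyl)methylidene]cyclohexa-2,5-dien-1-one (selaginellin A dimethyl ether) | Cc1ccc(-c2ccc(OC)cc2)c(C(=C2C=CC(=O)C=C2)c2ccccc2)c1C#Cc1ccc(OC)cc1 | intermediate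
18 | selaginellin A, 4-[{4'-hydroxy-3-[(4-hydroxyphenyl)ethynyl]-4-methylbiphenyl-2-yl}(phenyl)methylidene]cyclohexa-2,5-dien-1-one | Cc1ccc(-c2ccc(O)cc2)c(C(=C2C=CC(=O)C=C2)c2ccccc2)c1C#Cc1ccc(O)cc1 | target

**Step count and risks**

Total step count: 7. Longest linear sequence: 7 steps (from 1).

Steps most likely to fail:

Step 6. The first aldol adduct may dehydrate to the E-enone before the ring closes, 15 may lose CO2 before it adds (leaving an unactivated methyl ketone that does not close the ring), or the dialdehyde may be consumed by oligomerization. The fallback uses known chemistry, sets out from ketone 8 and comes back at 17. Br/Li exchange of (4-bromophenoxy)(tert-butyl)dimethylsilane with n-BuLi (THF, −78 °C) should give {4-[(tert-butyldimethylsilyl)oxy]phenyl}lithium F1, which adds to 8 to give the silyl-protected triarylmethanol F2. Bu4NF in THF then frees the p-hydroxytriarylmethanol F3, which loses water on acidification with AcOH (the classical fuchsone formation) to give 17.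

Step 5. The three-carbon unit may be lost by retro-aldol cleavage (back to ketone 8), the product may be deformylated by hydroxide, or the tertiary alkoxide may add to the neighbouring alkyne. The fallback sets out from 8 and comes back at 14. Br/Li exchange of 2-bromo-3,3-diethoxyprop-1-ene with t-BuLi (THF, −78 °C) should give (3,3-diethoxyprop-1-en-2-yl)lithium F4, which adds to 8 to give the tertiary allylic alcohol F5. Aqueous HCl in THF hydrolyses the acetal and moves the hydroxyl to the CH2 terminus by acid-catalysed 1,3-transposition through the diaryl-stabilized allyl cation, giving the hydroxymethyl enal F6. MnO2 in CH2Cl2 then oxidizes the allylic alcohol to 14.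

Step 4. The thermally fragile lithiopyrimidine may decompose by self-addition before it adds to the doubly ortho-substituted ketone. The fallback changes the order of events, sets out from 4 and comes back at 11. 10 is added to the less hindered dihalo ketone 4 to give the dihalo carbinol F7. Sonogashira coupling with 5 (PdCl2(PPh3)2, CuI, Et3N) gives the alkynyl chloro carbinol F8, and Suzuki–Miyaura coupling with 7 (Pd(OAc)2, XPhos, K3PO4) gives 11.

**Further compounds**

F1 | step 6 | {4-[(tert-butyldimethylsilyl)oxy]phenyl}lithium | [Li]c1ccc(O[Si](C)(C)C(C)(C)C)cc1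
F2 | step 6 | (±)-Ar{4-[(tert-butyldimethylsilyl)oxy]phenyl}(phenyl)methanol | Cc1ccc(-c2ccc(OC)cc2)c(C(O)(c2ccccc2)c2ccc(O[Si](C)(C)C(C)(C)C)cc2)c1C#Cc1ccc(OC)cc1
F3 | step 6 | (±)-Ar(4-hydroxyphenyl)(phenyl)methanol | Cc1ccc(-c2ccc(OC)cc2)c(C(O)(c2ccccc2)c2ccc(O)cc2)c1C#Cc1ccc(OC)cc1
F4 | step 5 | (3,3-diethoxyprop-1-en-2-yl)lithium | [Li]C(=C)C(OCC)OCC
F5 | step 5 | (±)-1-Ar-2-(diethoxymethyl)-1-phenylprop-2-en-1-ol | Cc1ccc(-c2ccc(OC)cc2)c(C(O)(C(=C)C(OCC)OCC)c2ccccc2)c1C#Cc1ccc(OC)cc1
F6 | step 5 | 3-Ar-2-(hydroxymethyl)-3-phenylprop-2-enal (E/Z mixture) | Cc1ccc(-c2ccc(OC)cc2)c(C(=C(CO)C=O)c2ccccc2)c1C#Cc1ccc(OC)cc1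
F7 | step 4 | (±)-(2-bromo-6-chloro-3-methylphenyl)(phenyl)(pyrimidin-5-yl)methanol | Cc1ccc(Cl)c(C(O)(c2ccccc2)c2cncnc2)c1Br
F8 | step 4 | (±)-{6-chloro-2-[(4-methoxyphenyl)ethynyl]-3-methylphenyl}(phenyl)(pyrimidin-5-yl)methanol | Cc1ccc(Cl)c(C(O)(c2ccccc2)c2cncnc2)c1C#Cc1ccc(OC)cc1
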